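## Retrosynthetic overview

1. The target comes from its decabenzyl ether by a final global hydrogenolysis. That ether comes from 3-O-galloylation of a (2R,3R)-flavan-3-ol that already carries the 5-O-gallate and a 7-O-benzyl group.
2. Key step: both stereocentres are set in one asymmetric transfer hydrogenation with dynamic kinetic resolution (ATH-DKR) of a racemic, C2-labile flavan-3-one. This avoids the cinnamyl/dihydroxylation/cyclisation/oxidation–reduction sequence and semisynthesis from a tea catechin.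
3. The flavan-3-one comes from hydride addition to a planar 3-hydroxyflavylium salt, followed by tautomerisation (anthocyanidin-reductase logic).
4. Ring C is the only ring formed. It comes from a Robinson acid condensation of a ring A salicylaldehyde with a ring B ω-hydroxyacetophenone. The 5-O/7-O distinction is settled on the aldehyde beforehand, by 4-O-benzylation and then a desymmetrising monoacylation.
5. Rings A and B and both galloyl rings are bought. Tri-O-benzylgallic acid supplies ring B and both esters.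

Assumption: the SMILES decodes as the natural 2,3-cis (2R,3R) series; 1 and 3 are purchasable; the (R,R) catalyst in step 8 is chosen by the CH/π model, with the C2 side of the ketone taking the place of the aryl group of acetophenone, and the mirror-image complex is equally available should the sense prove opposite.

## Route

Step 1
Reactants: 1 2,4,6-trihydroxybenzaldehyde
Product: 2 4-(benzyloxy)-2,6-dihydroxybenzaldehyde
Conditions: BnBr (1.0 equiv), CsHCO3 (1.1 equiv), MeCN, 60 °C
Reagents that add atoms: benzyl bromide, BrCc1ccccc1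
Why: Williamson etherification; the 4-OH, para to the formyl group and not hydrogen-bonded to it, is the most acidic phenol, so one equivalent of a weak base and BnBr alkylates it selectively, and no stereocentre is formed.

Step 2
Reactants: 3 3,4,5-tris(benzyloxy)benzoic acid
Product: 4 3,4,5-tris(benzyloxy)benzoyl chloride
Conditions: (COCl)2 (1.2 equiv), DMF (cat.), CH2Cl2, 0 °C to rt
Reagents that add atoms: oxalyl chloride, O=C(Cl)C(=O)Cl
Why: DMF-catalysed (Vilsmeier-type) acid chloride formation is routine for this acid and leaves aryl benzyl ethers untouched.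

Step 3
Reactants: 2 4-(benzyloxy)-2,6-dihydroxybenzaldehyde; 4 3,4,5-tris(benzyloxy)benzoyl chloride
Product: 5 5-(benzyloxy)-2-formyl-3-hydroxyphenyl 3,4,5-tris(benzyloxy)benzoate
Conditions: 4 (0.95 equiv, slow addition), Et3N (1.1 equiv), CH2Cl2, −20 to 0 °C
Reagents that add atoms: none
Why: O-acylation (nucleophilic acyl substitution) that desymmetrises two equivalent phenols; after the first acylation the remaining OH is locked in a strong hydrogen bond to the formyl group and reacts far more slowly, so the reaction stops at the monoester that later becomes the 5-O-gallate.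

Step 4
Reactants: 4 3,4,5-tris(benzyloxy)benzoyl chloride
Product: 6 2-diazo-1-[3,4,5-tris(benzyloxy)phenyl]ethan-1-one
Conditions: TMSCHN2 (2.0 M in hexanes, 1.5 equiv), THF/MeCN 1:1, 0 °C to rt
Reagents that add atoms: (trimethylsilyl)diazomethane, C[Si](C)(C)C=[N+]=[N-]
Why: Arndt–Eistert-type acylation of a diazoalkane; the diazo carbon attacks the aroyl chloride and chloride removes the silyl group, leaving the stabilised aryl diazoketone.

Step 5
Reactants: 6 2-diazo-1-[3,4,5-tris(benzyloxy)phenyl]ethan-1-one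
Product: 7 2-hydroxy-1-[3,4,5-tris(benzyloxy)phenyl]ethan-1-one
Conditions: 1 M aq. H2SO4 (cat.), 1,4-dioxane/H2O 4:1, 60 °C
Reagents that add atoms: water, O
Why: Acid-catalysed hydrolysis of an α-diazoketone; C-protonation gives a diazonium ion that water displaces with loss of nitrogen, under conditions where benzyl ethers are inert and Wolff rearrangement does not compete.

Step 6
Reactants: 5 5-(benzyloxy)-2-formyl-3-hydroxyphenyl 3,4,5-tris(benzyloxy)benzoate; 7 2-hydroxy-1-[3,4,5-tris(benzyloxy)phenyl]ethan-1-one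
Product: 9 7-(benzyloxy)-3-hydroxy-2-[3,4,5-tris(benzyloxy)phenyl]-5-{[3,4,5-tris(benzyloxy)benzoyl]oxy}chromenylium chloride, via (Z)-α-hydroxychalcone 8 (not isolated)
Conditions: dry HCl (g, saturation), EtOAc, 0 °C then 4 °C, 48 h; precipitation with Et2O/pentane
Reagents that add atoms: hydrogen chloride, Cl
Why: Robinson anthocyanidin synthesis; acid-catalysed aldol condensation of the enediol of 7 with the protonated aldehyde gives chalcone 8, which isomerises, adds its phenol to the aryl ketone and loses water to form the aromatic pyrylium ring C, while aroyl esters at O-5 are known to survive these anhydrous conditions and the planar cation has no stereocentre.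

Step 7
Reactants: 9 7-(benzyloxy)-3-hydroxy-2-[3,4,5-tris(benzyloxy)phenyl]-5-{[3,4,5-tris(benzyloxy)benzoyl]oxy}chromenylium chloride
Product: 11 racemic 7-(benzyloxy)-3-oxo-2-[3,4,5-tris(benzyloxy)phenyl]chroman-5-yl 3,4,5-tris(benzyloxy)benzoate, via flav-2-en-3-ol 10 (not isolated)
Conditions: diethyl 1,4-dihydro-2,6-dimethylpyridine-3,5-dicarboxylate (Hantzsch ester, 1.1 equiv), CH2Cl2, 0 °C to rt, Ar, 9 added slowly to the reductant
Reagents that add atoms: none
Why: Ionic hydride transfer from an NADH model to a benzopyrylium ion followed by keto–enol tautomerisation; attack at C4 gives enol 10 and any attack at C2 gives the isomeric flav-3-en-3-ol, both of which collapse to the same ketone 11, whose C2 centre is deliberately formed racemic.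

Step 8
Reactants: 11 racemic 7-(benzyloxy)-3-oxo-2-[3,4,5-tris(benzyloxy)phenyl]chroman-5-yl 3,4,5-tris(benzyloxy)benzoate
Product: 12 (2R,3R)-7-(benzyloxy)-3-hydroxy-2-[3,4,5-tris(benzyloxy)phenyl]chroman-5-yl 3,4,5-tris(benzyloxy)benzoate
Conditions: RuCl(p-cymene)[(R,R)-TsDPEN] (2 mol %), HCO2H (3 equiv), Et3N (5 equiv), EtOAc, 40 °C, Ar
Reagents that add atoms: none
Why: Proposed new method: the C2–H of 11 is flanked by a carbonyl, an aryl and an aryloxy group, so Et3N epimerises it through achiral enol 10 faster than reduction occurs, while the bifunctional Ru–H/N–H catalyst delivers H−/H+ by an outer-sphere path only to the (2R)-ketone and only on the face anti to the pseudo-equatorial 2-aryl group (the same face that bulky borohydrides use on flavan-3-ones), giving the axial 3-OH and setting C2 and C3 together as 2R,3R (cis); the closest known reaction type is the Noyori–Ikariya ATH-DKR of α-aryl cyclic ketones such as isoflavanones and 2-aryltetralones.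

Step 9
Reactants: 12 (2R,3R)-7-(benzyloxy)-3-hydroxy-2-[3,4,5-tris(benzyloxy)phenyl]chroman-5-yl 3,4,5-tris(benzyloxy)benzoate; 4 3,4,5-tris(benzyloxy)benzoyl chloride
Product: 13 (2R,3R)-7-(benzyloxy)-2-[3,4,5-tris(benzyloxy)phenyl]chromane-3,5-diyl bis[3,4,5-tris(benzyloxy)benzoate]
Conditions: 4 (1.5 equiv), Et3N (2 equiv), DMAP (0.2 equiv), CH2Cl2, rt
Reagents that add atoms: none
Why: DMAP-catalysed esterification of the axial 3-OH with the acid chloride is the standard galloylation of epi-series flavan-3-ols and touches no C–O bond at a stereocentre, and even a 5-to-3 acyl shift in 12 would be harmless because both esters carry the same acyl group and lead to the same 13.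

Step 10
Reactants: 13 (2R,3R)-7-(benzyloxy)-2-[3,4,5-tris(benzyloxy)phenyl]chromane-3,5-diyl bis[3,4,5-tris(benzyloxy)benzoate]
Product: 14 (−)-epigallocatechin 3,5-di-O-gallate, (2R,3R)-7-hydroxy-2-(3,4,5-trihydroxyphenyl)chromane-3,5-diyl bis(3,4,5-trihydroxybenzoate)
Conditions: H2 (1 atm), 20 % Pd(OH)2/C, THF/MeOH 1:1, rt, then filtration under Ar
Reagents that add atoms: none
Why: Heterogeneous catalytic hydrogenolysis removes all ten O-benzyl groups under neutral conditions that spare both esters, the C2–O1 bond and both stereocentres, as established for perbenzylated epi-catechin gallates.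

## Compound list

1 | 2,4,6-trihydroxybenzaldehyde | O=Cc1c(O)cc(O)cc1O | starting material
2 | 4-(benzyloxy)-2,6-dihydroxybenzaldehyde | O=Cc1c(O)cc(OCc2ccccc2)cc1O | intermediate
3 | 3,4,5-tris(benzyloxy)benzoic acid | OC(=O)c1cc(OCc2ccccc2)c(OCc2ccccc2)c(OCc2ccccc2)c1 | starting material
4 | 3,4,5-tris(benzyloxy)benzoyl chloride | ClC(=O)c1cc(OCc2ccccc2)c(OCc2ccccc2)c(OCc2ccccc2)c1 | intermediate
5 | 5-(benzyloxy)-2-formyl-3-hydroxyphenyl 3,4,5-tris(benzyloxy)benzoate | O=Cc1c(O)cc(OCc2ccccc2)cc1OC(=O)c1cc(OCc2ccccc2)c(OCc2ccccc2)c(OCc2ccccc2)c1 | intermediate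
6 | 2-diazo-1-[3,4,5-tris(benzyloxy)phenyl]ethan-1-one | [N-]=[N+]=CC(=O)c1cc(OCc2ccccc2)c(OCc2ccccc2)c(OCc2ccccc2)c1 | intermediate
7 | 2-hydroxy-1-[3,4,5-tris(benzyloxy)phenyl]ethan-1-one | OCC(=O)c1cc(OCc2ccccc2)c(OCc2ccccc2)c(OCc2ccccc2)c1 | intermediate
8 | 5-(benzyloxy)-3-hydroxy-2-{(1Z)-2-hydroxy-3-oxo-3-[3,4,5-tris(benzyloxy)phenyl]prop-1-en-1-yl}phenyl 3,4,5-tris(benzyloxy)benzoate ((Z)-α-hydroxychalcone) | O=C(c1cc(OCc2ccccc2)c(OCc2ccccc2)c(OCc2ccccc2)c1)/C(O)=C/c1c(O)cc(OCc2ccccc2)cc1OC(=O)c1cc(OCc2ccccc2)c(OCc2ccccc2)c(OCc2ccccc2)c1 | intermediate (not isolated)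
9 | 7-(benzyloxy)-3-hydroxy-2-[3,4,5-tris(benzyloxy)phenyl]-5-{[3,4,5-tris(benzyloxy)benzoyl]oxy}chromenylium chloride | [Cl-].O=C(Oc1cc(OCc2ccccc2)cc2[o+]c(-c3cc(OCc4ccccc4)c(OCc4ccccc4)c(OCc4ccccc4)c3)c(O)cc12)c1cc(OCc2ccccc2)c(OCc2ccccc2)c(OCc2ccccc2)c1 | intermediate
10 | 7-(benzyloxy)-3-hydroxy-2-[3,4,5-tris(benzyloxy)phenyl]-4H-chromen-5-yl 3,4,5-tris(benzyloxy)benzoate (flav-2-en-3-ol) | O=C(Oc1cc(OCc2ccccc2)cc2OC(c3cc(OCc4ccccc4)c(OCc4ccccc4)c(OCc4ccccc4)c3)=C(O)Cc12)c1cc(OCc2ccccc2)c(OCc2ccccc2)c(OCc2ccccc2)c1 | intermediate (not isolated)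
11 | racemic 7-(benzyloxy)-3-oxo-2-[3,4,5-tris(benzyloxy)phenyl]chroman-5-yl 3,4,5-tris(benzyloxy)benzoate (C2 racemic and labile, so drawn without a descriptor) | O=C(Oc1cc(OCc2ccccc2)cc2OC(c3cc(OCc4ccccc4)c(OCc4ccccc4)c(OCc4ccccc4)c3)C(=O)Cc12)c1cc(OCc2ccccc2)c(OCc2ccccc2)c(OCc2ccccc2)c1 | intermediate
12 | (2R,3R)-7-(benzyloxy)-3-hydroxy-2-[3,4,5-tris(benzyloxy)phenyl]chroman-5-yl 3,4,5-tris(benzyloxy)benzoate | O=C(Oc1cc(OCc3ccccc3)cc2c1C[C@@H](O)[C@@H](c1cc(OCc3ccccc3)c(OCc3ccccc3)c(OCc3ccccc3)c1)O2)c1cc(OCc2ccccc2)c(OCc2ccccc2)c(OCc2ccccc2)c1 | intermediate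
13 | (2R,3R)-7-(benzyloxy)-2-[3,4,5-tris(benzyloxy)phenyl]chromane-3,5-diyl bis[3,4,5-tris(benzyloxy)benzoate] | O=C(Oc1cc(OCc3ccccc3)cc2c1C[C@@H](OC(=O)c1cc(OCc3ccccc3)c(OCc3ccccc3)c(OCc3ccccc3)c1)[C@@H](c1cc(OCc3ccccc3)c(OCc3ccccc3)c(OCc3ccccc3)c1)O2)c1cc(OCc2ccccc2)c(OCc2ccccc2)c(OCc2ccccc2)c1 | intermediate
14 | (−)-epigallocatechin 3,5-di-O-gallate, (2R,3R) | O=C(Oc1cc(O)cc2c1C[C@@H](OC(=O)c1cc(O)c(O)c(O)c1)[C@@H](c1cc(O)c(O)c(O)c1)O2)c1cc(O)c(O)c(O)c1 | target

## Step count and risk assessment

Total step count: 10.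
Longest linear sequence: 8 steps (3 → 4 → 6 → 7 → 9 → 11 → 12 → 13 → 14).

**Step 6 (Robinson condensation with a free ketol).**
- Risks: side reactions of the α-ketol in strong acid, sluggish aldol on the electron-rich aldehyde, and chloride-induced loss of the 7- or 4'-benzyl group from the cation.
- The fallback sets out from 4 and 5 and comes back to the route at 11. It introduces O-3 only after ring C is closed.
- Compound 4 is methylated with Me2CuLi (THF, −78 °C) to 3,4,5-tris(benzyloxy)acetophenone F1. This plain aryl methyl ketone is the best substrate class for the condensation.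
- With 5 (HCl, EtOAc, 0 °C) it gives the 3-deoxyflavylium chloride F2, and Hantzsch ester (CH2Cl2, 0 °C) reduces this to the 4H-flavene F3.
- Dimethyldioxirane (acetone/CH2Cl2, −40 °C) epoxidises the enol ether to the labile racemic 2,3-epoxyflavan F4.
- On warming to 0 °C with Zn(OTf)2 (5 mol %), F4 opens to the C2 oxocarbenium ion and undergoes a 1,2-hydride shift (Meinwald-type epoxy-ether rearrangement) to 11.
- A 2H-flavene regioisomer from the reduction would reach the same ketone through its 3,4-epoxide.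

**Step 8 (ATH-DKR).**
- Risks: epimerisation at C2 too slow, so that only a kinetic resolution results, or modest facial discrimination on a non-conjugated ketone.
- The fallback sets out from 11 and comes back at 12. It separates relative control from absolute control.
- LiBH(s-Bu)3 (THF, −78 °C, NH4Cl quench) attacks anti to the 2-aryl group and gives the racemic cis alcohol, that is, 12 together with its mirror image, the (2S,3S)-alcohol F5.
- Preparative supercritical-fluid chromatography on an amylose tris(3,5-dimethylphenylcarbamate) phase delivers 12.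
- F5 is oxidised with Dess–Martin periodinane back to the ketone, which racemises with Et3N to 11 and is recycled, so no material is lost in principle.

**Step 1 (regioselective mono-benzylation).**
- Risks: 2-O- and di-O-benzylation, and C-benzylation of the phloroglucinol nucleus.
- The fallback sets out from 1 and comes back at 2. It protects everything and then uses the formyl group as a directing group.
- Excess BnBr/K2CO3 (DMF, 60 °C) gives 2,4,6-tris(benzyloxy)benzaldehyde F6.
- MgBr2·OEt2 (3 equiv, toluene/Et2O, 80 °C) chelates to the carbonyl oxygen and cleaves only the two ortho benzyl ethers, leaving the para ether in place to give 2.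

## Further compounds

F1 | step 6 | 3,4,5-tris(benzyloxy)acetophenone | CC(=O)c1cc(OCc2ccccc2)c(OCc2ccccc2)c(OCc2ccccc2)c1
F2 | step 6 | 7-(benzyloxy)-2-[3,4,5-tris(benzyloxy)phenyl]-5-{[3,4,5-tris(benzyloxy)benzoyl]oxy}chromenylium chloride (3-deoxyflavylium chloride) | [Cl-].O=C(Oc1cc(OCc2ccccc2)cc2[o+]c(-c3cc(OCc4ccccc4)c(OCc4ccccc4)c(OCc4ccccc4)c3)ccc12)c1cc(OCc2ccccc2)c(OCc2ccccc2)c(OCc2ccccc2)c1
F3 | step 6 | 7-(benzyloxy)-2-[3,4,5-tris(benzyloxy)phenyl]-4H-chromen-5-yl 3,4,5-tris(benzyloxy)benzoate (4H-flavene) | O=C(Oc1cc(OCc2ccccc2)cc2OC(c3cc(OCc4ccccc4)c(OCc4ccccc4)c(OCc4ccccc4)c3)=CCc12)c1cc(OCc2ccccc2)c(OCc2ccccc2)c(OCc2ccccc2)c1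
F4 | step 6 | racemic 2,3-epoxyflavan derived from F3 (cis-fused oxirane, relative configuration fixed by the ring) | O=C(Oc1cc(OCc2ccccc2)cc2OC3(c4cc(OCc5ccccc5)c(OCc5ccccc5)c(OCc5ccccc5)c4)OC3Cc12)c1cc(OCc2ccccc2)c(OCc2ccccc2)c(OCc2ccccc2)c1
F5 | step 8 | (2S,3S)-7-(benzyloxy)-3-hydroxy-2-[3,4,5-tris(benzyloxy)phenyl]chroman-5-yl 3,4,5-tris(benzyloxy)benzoate (enantiomer of 12) | O=C(Oc1cc(OCc3ccccc3)cc2c1C[C@H](O)[C@H](c1cc(OCc3ccccc3)c(OCc3ccccc3)c(OCc3ccccc3)c1)O2)c1cc(OCc2ccccc2)c(OCc2ccccc2)c(OCc2ccccc2)c1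
F6 | step 1 | 2,4,6-tris(benzyloxy)benzaldehyde | O=Cc1c(OCc2ccccc2)cc(OCc2ccccc2)cc1OCc1ccccc1
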